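**Retrosynthetic overview**

1. The target ⇐ its tris-MOM ether (global deprotection). Ring C ⇐ a racemic cyclic enol acetal (2-aryl-4-methylidene-4H-1,3-benzodioxine) by an enantioconvergent, chiral-acid-catalysed [1,3] O-to-C shift (Petasis–Ferrier type) that forms the C2–C3 bond, unveils the C4 ketone and sets the C2 stereocentre in one operation.
2. Enol acetal ⇐ 2-aryl-4H-1,3-benzodioxin-4-one (titanium carbene methylenation) ⇐ prenylated salicylic acid + chromene aldehyde (acylal condensation).
3. Salicylic acid ⇐ methyl 2,4,6-trihydroxybenzoate (bis-MOM ether, O-prenylation, para-Claisen–Cope through the oxygen that becomes O1, which places the prenyl group on C6 by construction). Aldehyde ⇐ resorcinol (chromanone, chromene, ortho-formylation, MOM ether).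
4. Ring order: the pyran ring of the ring-B chromene first, then a temporary 1,3-dioxine ring on ring A, then ring C last; the benzene rings A and B are bought.
5. Enabling feature: C2 lies between O1 and C1′ of ring B, whose oxygens at C2′ and C4′ are ortho and para to C1′ and stabilise a cation at C2, while C3 is the enol carbon of the C4 aryl ketone on ring A. O1–C2 and C3–C4=O are thus an oxocarbenium/enol pair that can be stored as its O-linked isomer (C2–O–C4=CH2).

Key step: step 11

Remark: the acetal carbon of the dioxinone and of the enol acetal is carried as the racemate because the key step erases it; the sense of induction of the chiral acid cannot be predicted with certainty, so the catalyst enantiomer is to be assigned in a first run (both are available).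

**Route**

Step 1
Reactants: 1 resorcinol; 2 3-methylbut-2-enoic acid
Product: 3 7-hydroxy-2,2-dimethylchroman-4-one
Conditions: P2O5, MeSO3H, 70 °C
Reagents that add atoms: none
Why: Friedel–Crafts acylation of resorcinol at C4 followed by intramolecular oxa-Michael addition of the ortho hydroxyl is the standard entry to 2,2-dimethylchroman-4-ones, the position between the two hydroxyls being the hindered one; no stereocentre is formed.

Step 2
Reactants: 3 7-hydroxy-2,2-dimethylchroman-4-one
Product: 5 2,2-dimethyl-2H-chromen-7-ol, via benzylic alcohol 4 (not isolated)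
Conditions: NaBH4, MeOH/THF, 0 °C → rt; extractive work-up; then p-TsOH·H2O (cat.), toluene, 60 °C
Reagents that add atoms: none
Why: Borohydride reduction of the aryl ketone gives a para-hydroxybenzylic alcohol (racemic, its stereocentre is destroyed again) that should lose water under mild acid catalysis (E1 dehydration through the oxygen-stabilised benzylic cation) to the conjugated 2H-chromene.

Step 3
Reactants: 5 2,2-dimethyl-2H-chromen-7-ol
Product: 7 7-hydroxy-2,2-dimethyl-2H-chromene-6-carbaldehyde, via hydroxymethyl phenol 6 (not isolated)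
Conditions: MgCl2, Et3N, (CH2O)n, MeCN, reflux
Reagents that add atoms: paraformaldehyde (as formaldehyde), C=O
Why: Magnesium-phenoxide-directed ortho-formylation (Casnati–Skattebøl reaction) delivers formaldehyde only ortho to the free hydroxyl, C6 being unhindered and para to the ring oxygen whereas C8 lies between two oxygens, and the hydroxymethyl intermediate is oxidised in the flask by a second formaldehyde through hydride transfer.

Step 4
Reactants: 7 7-hydroxy-2,2-dimethyl-2H-chromene-6-carbaldehyde
Product: 8 7-(methoxymethoxy)-2,2-dimethyl-2H-chromene-6-carbaldehyde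
Conditions: MOMCl, K2CO3, acetone, 0 °C → reflux
Reagents that add atoms: chloromethyl methyl ether, COCCl
Why: Williamson-type O-alkylation of the phenoxide with the reactive alpha-chloro ether masks the hydroxyl that would otherwise interfere with acylal formation and with the titanium reagent.

Step 5
Reactants: 9 methyl 2,4,6-trihydroxybenzoate
Product: 10 methyl 2-hydroxy-4,6-bis(methoxymethoxy)benzoate
Conditions: MOMCl (2.1 equiv), K2CO3, acetone, 0 °C → rt
Reagents that add atoms: chloromethyl methyl ether, COCCl
Why: O-Alkylation takes the para hydroxyl and one of the two equivalent ortho hydroxyls, after which the last hydroxyl is held in a hydrogen bond to the ester carbonyl and reacts much more slowly, so the bis-ether is the expected main product (selective protection).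

Step 6
Reactants: 10 methyl 2-hydroxy-4,6-bis(methoxymethoxy)benzoate
Product: 11 methyl 2,4-bis(methoxymethoxy)-6-[(3-methylbut-2-en-1-yl)oxy]benzoate
Conditions: prenyl bromide, K2CO3, DMF, rt → 50 °C
Reagents that add atoms: 1-bromo-3-methylbut-2-ene, CC(C)=CCBr
Why: Williamson etherification with the primary allylic bromide (SN2) converts the remaining chelated phenol, the oxygen that becomes O1 of the target, into its prenyl ether.

Step 7
Reactants: 11 methyl 2,4-bis(methoxymethoxy)-6-[(3-methylbut-2-en-1-yl)oxy]benzoate
Product: 14 methyl 6-hydroxy-2,4-bis(methoxymethoxy)-3-(3-methylbut-2-en-1-yl)benzoate, via ortho-dienone 12 (not isolated), via para-dienone 13 (not isolated)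
Conditions: N,N-diethylaniline, 200 °C, argon
Reagents that add atoms: none
Why: Aromatic Claisen rearrangement to the free ortho carbon, Cope rearrangement of the crowded ortho-dienone and tautomerisation (para-Claisen–Cope sequence, known for ortho-acyl aryl prenyl ethers flanked by alkoxy groups) should place an unrearranged prenyl group para to the oxygen, between the two MOM ethers, and return the free phenol, which fixes the C6 regiochemistry of the target.

Step 8
Reactants: 14 methyl 6-hydroxy-2,4-bis(methoxymethoxy)-3-(3-methylbut-2-en-1-yl)benzoate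
Product: 15 6-hydroxy-2,4-bis(methoxymethoxy)-3-(3-methylbut-2-en-1-yl)benzoic acid
Conditions: LiOH·H2O, THF/MeOH/H2O, 60 °C; then 1 M HCl to pH 4, 0 °C
Reagents that add atoms: lithium hydroxide, [Li+].[OH-]
Why: Saponification of the salicylate ester, assisted by the neighbouring phenoxide, should give the acid, and acidification only to pH 4 in the cold avoids protodecarboxylation and loss of MOM groups.

Step 9
Reactants: 15 6-hydroxy-2,4-bis(methoxymethoxy)-3-(3-methylbut-2-en-1-yl)benzoic acid; 8 7-(methoxymethoxy)-2,2-dimethyl-2H-chromene-6-carbaldehyde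
Product: 17 rac-5,7-bis(methoxymethoxy)-2-[7-(methoxymethoxy)-2,2-dimethyl-2H-chromen-6-yl]-6-(3-methylbut-2-en-1-yl)-4H-1,3-benzodioxin-4-one, via bis(trimethylsilyl) derivative 16 (not isolated)
Conditions: HMDS, THF, 50 °C, evaporate; then 8, TMSOTf (0.2 equiv), CH2Cl2, −78 °C; pyridine quench
Reagents that add atoms: none
Why: Silylation of both acidic groups followed by TMSOTf-catalysed condensation with the aldehyde at low temperature (acetalisation of a bis-silylated hydroxy acid, the union step of the Petasis–Ferrier tactic) should form the six-membered acylal with loss of hexamethyldisiloxane, the single free phenol ensuring that O1 is the oxygen para to the prenyl group; the acetal centre forms as the racemate, which is of no consequence.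

Step 10
Reactants: 17 rac-2-aryl-5,7-bis(methoxymethoxy)-6-prenyl-4H-1,3-benzodioxin-4-one
Product: 18 rac-5,7-bis(methoxymethoxy)-2-[7-(methoxymethoxy)-2,2-dimethyl-2H-chromen-6-yl]-4-methylidene-6-(3-methylbut-2-en-1-yl)-4H-1,3-benzodioxine
Conditions: Cp2TiMe2 (2.5 equiv), toluene/THF, 65 °C, dark; filtration through basic alumina
Reagents that add atoms: dimethyltitanocene, [CH3-].[CH3-].c1cc[cH-]c1.c1cc[cH-]c1.[Ti+4]
Why: Carbonyl methylenation of the lactone by the titanium carbene Cp2Ti=CH2 generated thermally from Cp2TiMe2 (Petasis methylenation) is neither acidic nor basic, tolerates acetals, MOM ethers and both alkenes, and should convert the acylal into the cyclic enol acetal.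

Step 11
Reactants: 18 rac-2-aryl-4-methylidene-4H-1,3-benzodioxine
Product: 20 (2S)-5,7-bis(methoxymethoxy)-2-[7-(methoxymethoxy)-2,2-dimethyl-2H-chromen-6-yl]-6-(3-methylbut-2-en-1-yl)-2,3-dihydro-4H-chromen-4-one, via oxocarbenium enol ion pair 19 (not isolated)
Conditions: TRIP [3,3′-bis(2,4,6-triisopropylphenyl)-1,1′-binaphthyl-2,2′-diyl hydrogen phosphate] (10 mol%, enantiomer giving the 2S flavanone), 4 Å MS, toluene, −20 °C; Et3N quench
Reagents that add atoms: none
Why: Proposed new method: the chiral phosphoric acid protonates the enol-acetal oxygen of 18 and the C2–O bond to that oxygen ionises, because the aryloxycarbenium ion at C2 is stabilised by the ortho and para oxygens of ring B; this leaves the enol of the ring-A ketone hydrogen-bonded to the chiral phosphate in ion pair 19, and its carbon terminus C3 recombines with C2 in a [1,3] O-to-C shift made irreversible by formation of the aryl ketone. The closest known reaction types are the Petasis–Ferrier rearrangement of 4-methylidene-1,3-dioxanes to tetrahydropyran-4-ones with Me2AlCl and the chiral-phosphoric-acid-catalysed aza-Petasis–Ferrier rearrangement of racemic hemiaminal vinyl ethers, and asymmetric Prins cyclisations of salicylaldehyde-derived oxocarbenium ions under confined chiral acids support anion control of this kind of cation. Ring C is closed in a 6-(enolendo)-endo-trig mode, the oxocarbenium C=O+ lying inside the forming ring. The C2 stereocentre is controlled by the catalyst alone: the acetal centre of racemic 18 is erased on ionisation (enantioconvergent), and the phosphate, bound to the enol OH and paired with the cation, selects the face of C2. The step needs C- over O-recombination (O-return only regenerates 18), ionisation in preference to C-protonation of the enol ether (reversible, so it drains back) and exclusion of water (molecular sieves), while the tether that holds C3 six atoms from C2 secures the regiochemistry. The catalyst enantiomer that gives the 2S product is fixed in a first experiment.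

Step 12
Reactants: 20 (2S)-tris-MOM flavanone
Product: 21 (2S)-5,7-dihydroxy-2-(7-hydroxy-2,2-dimethyl-2H-chromen-6-yl)-6-(3-methylbut-2-en-1-yl)-2,3-dihydro-4H-chromen-4-one
Conditions: conc. HCl (cat.), MeOH/THF, 0 °C → rt
Reagents that add atoms: none
Why: Acid-catalysed transacetalisation of the three aryl MOM ethers to dimethoxymethane in methanol is standard for prenylated flavanones, and the mild conditions are chosen so that the C2 stereocentre, the prenyl group and the chromene should stay untouched.

**Compound list**

1 | resorcinol (benzene-1,3-diol) | Oc1cccc(O)c1 | starting material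
2 | 3-methylbut-2-enoic acid | CC(C)=CC(=O)O | starting material
3 | 7-hydroxy-2,2-dimethylchroman-4-one | CC1(C)CC(=O)c2ccc(O)cc2O1 | intermediate
4 | 2,2-dimethylchromane-4,7-diol (racemic benzylic alcohol, formed in the flask) | CC1(C)CC(O)c2ccc(O)cc2O1 | intermediate
5 | 2,2-dimethyl-2H-chromen-7-ol | CC1(C)C=Cc2ccc(O)cc2O1 | intermediate
6 | 6-(hydroxymethyl)-2,2-dimethyl-2H-chromen-7-ol (formed in the flask) | CC1(C)C=Cc2cc(CO)c(O)cc2O1 | intermediate
7 | 7-hydroxy-2,2-dimethyl-2H-chromene-6-carbaldehyde | CC1(C)C=Cc2cc(C=O)c(O)cc2O1 | intermediate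
8 | 7-(methoxymethoxy)-2,2-dimethyl-2H-chromene-6-carbaldehyde | CC1(C)C=Cc2cc(C=O)c(OCOC)cc2O1 | intermediate
9 | methyl 2,4,6-trihydroxybenzoate | COC(=O)c1c(O)cc(O)cc1O | starting material
10 | methyl 2-hydroxy-4,6-bis(methoxymethoxy)benzoate | COC(=O)c1c(O)cc(OCOC)cc1OCOC | intermediate
11 | methyl 2,4-bis(methoxymethoxy)-6-[(3-methylbut-2-en-1-yl)oxy]benzoate | COC(=O)c1c(OCOC)cc(OCOC)cc1OCC=C(C)C | intermediate
12 | methyl 2,4-bis(methoxymethoxy)-5-(2-methylbut-3-en-2-yl)-6-oxocyclohexa-1,3-diene-1-carboxylate (racemic ortho-dienone, formed in the flask) | COC(=O)C1=C(OCOC)C=C(OCOC)C(C(C)(C)C=C)C1=O | intermediate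
13 | methyl 2,4-bis(methoxymethoxy)-3-(3-methylbut-2-en-1-yl)-6-oxocyclohexa-1,4-diene-1-carboxylate (racemic para-dienone, formed in the flask) | COC(=O)C1=C(OCOC)C(CC=C(C)C)C(OCOC)=CC1=O | intermediate
14 | methyl 6-hydroxy-2,4-bis(methoxymethoxy)-3-(3-methylbut-2-en-1-yl)benzoate | COC(=O)c1c(O)cc(OCOC)c(CC=C(C)C)c1OCOC | intermediate
15 | 6-hydroxy-2,4-bis(methoxymethoxy)-3-(3-methylbut-2-en-1-yl)benzoic acid | OC(=O)c1c(O)cc(OCOC)c(CC=C(C)C)c1OCOC | intermediate
16 | trimethylsilyl 2,4-bis(methoxymethoxy)-3-(3-methylbut-2-en-1-yl)-6-[(trimethylsilyl)oxy]benzoate (formed in the flask) | C[Si](C)(C)OC(=O)c1c(O[Si](C)(C)C)cc(OCOC)c(CC=C(C)C)c1OCOC | intermediate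
17 | rac-5,7-bis(methoxymethoxy)-2-[7-(methoxymethoxy)-2,2-dimethyl-2H-chromen-6-yl]-6-(3-methylbut-2-en-1-yl)-4H-1,3-benzodioxin-4-one | O=C1OC(c2cc3c(cc2OCOC)OC(C)(C)C=C3)Oc2cc(OCOC)c(CC=C(C)C)c(OCOC)c21 | intermediate
18 | rac-5,7-bis(methoxymethoxy)-2-[7-(methoxymethoxy)-2,2-dimethyl-2H-chromen-6-yl]-4-methylidene-6-(3-methylbut-2-en-1-yl)-4H-1,3-benzodioxine | C=C1OC(c2cc3c(cc2OCOC)OC(C)(C)C=C3)Oc2cc(OCOC)c(CC=C(C)C)c(OCOC)c21 | intermediate
19 | aryloxycarbenium ion carrying the ring-A ketone enol (cation of the ion pair with the chiral phosphate, formed in the flask) | C=C(O)c1c(OCOC)c(CC=C(C)C)c(OCOC)cc1[O+]=Cc1cc2c(cc1OCOC)OC(C)(C)C=C2 | intermediate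
20 | (2S)-5,7-bis(methoxymethoxy)-2-[7-(methoxymethoxy)-2,2-dimethyl-2H-chromen-6-yl]-6-(3-methylbut-2-en-1-yl)-2,3-dihydro-4H-chromen-4-one | CC(C)=CCc1c(OCOC)cc2c(c1OCOC)C(=O)C[C@@H](c1cc3c(cc1OCOC)OC(C)(C)C=C3)O2 | intermediate
21 | (2S)-5,7-dihydroxy-2-(7-hydroxy-2,2-dimethyl-2H-chromen-6-yl)-6-(3-methylbut-2-en-1-yl)-2,3-dihydro-4H-chromen-4-one | CC(C)=CCc1c(O)cc2c(c1O)C(=O)C[C@@H](c1cc3c(cc1O)OC(C)(C)C=C3)O2 | target

**Step count and risks**

Total step count: 12.
Longest linear sequence: 8 steps (steps 5 to 12; the sequence of steps 1 to 4 and 9 to 12 is equally long).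

Steps most likely to fail:

1. Step 11 (Proposed new method). What may go wrong: C-protonation of the enol ether followed by hydrolytic or oligomerising loss of the oxocarbenium ion, or poor facial selectivity in the recombination. Fallback with known chemistry, setting out from 18 and returning at 20: brief treatment with PPTS in wet acetone hydrolyses the enol acetal to the methyl ketone 1-[6-hydroxy-2,4-bis(methoxymethoxy)-3-(3-methylbut-2-en-1-yl)phenyl]ethan-1-one F1, with return of aldehyde 8. Claisen–Schmidt condensation of the two (KOH, EtOH, rt) gives the (E)-2′-hydroxychalcone F2. NaOAc in refluxing EtOH closes it by oxa-Michael addition to the racemic tris-MOM flavanone F3. Kinetic resolution by asymmetric transfer hydrogenation (RuCl(p-cymene)[TsDPEN] of the appropriate configuration, HCO2H/Et3N, rt), which leaves the prenyl and chromene alkenes alone, reduces the 2R ketone to the (2R,4R)-cis-flavan-4-ol F4 and leaves 20, at most half of the material.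

2. Step 9. What may go wrong: protodecarboxylation of the electron-rich salicylic acid, reversal or ionisation of the acid-labile acylal, and loss of MOM groups under the silyl Lewis acid. Fallback, setting out from 14 and 8 and returning at 17: NaBH4 reduces 8 to [7-(methoxymethoxy)-2,2-dimethyl-2H-chromen-6-yl]methanol F5. Mitsunobu etherification (PPh3, DIAD, THF) with phenol 14 gives the aryl benzyl ether methyl 2,4-bis(methoxymethoxy)-6-{[7-(methoxymethoxy)-2,2-dimethyl-2H-chromen-6-yl]methoxy}-3-(3-methylbut-2-en-1-yl)benzoate F6. Forcing saponification (LiOH, aqueous DMSO, 80 °C) gives the corresponding benzoic acid F7. DDQ (CH2Cl2, 4 Å MS, 0 °C) then abstracts hydride from the doubly oxygen-activated benzylic ether position and the carboxyl group traps the oxocarbenium ion (oxidative acetalisation), closing the dioxinone ring of 17 without a free hydroxy acid ever meeting a Lewis acid.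

3. Step 12. What may go wrong: acid-induced addition of methanol to the electron-rich chromene double bond, cyclisation of the prenyl group onto a neighbouring phenol, or racemisation through ionisation of the C2–O1 bond once the 2′-hydroxyl is free. Fallback, setting out from 20 and returning at 21: non-protic transprotection with TMSOTf and 2,2′-bipyridyl (CH2Cl2, 0 °C) converts the aryl MOM ethers into the tris(trimethylsilyl) ether (2S)-5,7-bis[(trimethylsilyl)oxy]-2-{2,2-dimethyl-7-[(trimethylsilyl)oxy]-2H-chromen-6-yl}-6-(3-methylbut-2-en-1-yl)-2,3-dihydro-4H-chromen-4-one F8, which water hydrolyses at neutral pH to 21.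

**Further compounds**

F1 | step 11 | 1-[6-hydroxy-2,4-bis(methoxymethoxy)-3-(3-methylbut-2-en-1-yl)phenyl]ethan-1-one | CC(=O)c1c(O)cc(OCOC)c(CC=C(C)C)c1OCOC
F2 | step 11 | (E)-1-[6-hydroxy-2,4-bis(methoxymethoxy)-3-(3-methylbut-2-en-1-yl)phenyl]-3-[7-(methoxymethoxy)-2,2-dimethyl-2H-chromen-6-yl]prop-2-en-1-one | O=C(/C=C/c1cc2c(cc1OCOC)OC(C)(C)C=C2)c1c(O)cc(OCOC)c(CC=C(C)C)c1OCOC
F3 | step 11 | rac-5,7-bis(methoxymethoxy)-2-[7-(methoxymethoxy)-2,2-dimethyl-2H-chromen-6-yl]-6-(3-methylbut-2-en-1-yl)-2,3-dihydro-4H-chromen-4-one | CC(C)=CCc1c(OCOC)cc2c(c1OCOC)C(=O)CC(c1cc3c(cc1OCOC)OC(C)(C)C=C3)O2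
F4 | step 11 | (2R,4R)-5,7-bis(methoxymethoxy)-2-[7-(methoxymethoxy)-2,2-dimethyl-2H-chromen-6-yl]-6-(3-methylbut-2-en-1-yl)chroman-4-ol (2,4-cis) | CC(C)=CCc1c(OCOC)cc2c(c1OCOC)[C@H](O)C[C@H](c1cc3c(cc1OCOC)OC(C)(C)C=C3)O2
F5 | step 9 | [7-(methoxymethoxy)-2,2-dimethyl-2H-chromen-6-yl]methanol | CC1(C)C=Cc2cc(CO)c(OCOC)cc2O1
F6 | step 9 | methyl 2,4-bis(methoxymethoxy)-6-{[7-(methoxymethoxy)-2,2-dimethyl-2H-chromen-6-yl]methoxy}-3-(3-methylbut-2-en-1-yl)benzoate | COC(=O)c1c(OCc2cc3c(cc2OCOC)OC(C)(C)C=C3)cc(OCOC)c(CC=C(C)C)c1OCOC
F7 | step 9 | 2,4-bis(methoxymethoxy)-6-{[7-(methoxymethoxy)-2,2-dimethyl-2H-chromen-6-yl]methoxy}-3-(3-methylbut-2-en-1-yl)benzoic acid | OC(=O)c1c(OCc2cc3c(cc2OCOC)OC(C)(C)C=C3)cc(OCOC)c(CC=C(C)C)c1OCOC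
F8 | step 12 | (2S)-5,7-bis[(trimethylsilyl)oxy]-2-{2,2-dimethyl-7-[(trimethylsilyl)oxy]-2H-chromen-6-yl}-6-(3-methylbut-2-en-1-yl)-2,3-dihydro-4H-chromen-4-one | CC(C)=CCc1c(O[Si](C)(C)C)cc2c(c1O[Si](C)(C)C)C(=O)C[C@@H](c1cc3c(cc1O[Si](C)(C)C)OC(C)(C)C=C3)O2
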